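If the loading of L is what counts, X at 20 h goes in proportion to it; if the step G + Z → X is what counts, X ignores it. Two chemists hold these views about this flask.

| flask | G | Q | L | remark | time |
|---|---|---|---|---|---|
| alpha | 0.20 M | 0.60 equiv | 5.2 mol% | run made earlier |  |
| delta | 0.20 M | 0.60 equiv | 8.1 mol% | run made earlier |  |
| zeta | 0.30 M | 0.60 equiv | 3.7 mol% | run made earlier |  |
| flask | 0.20 M | 0.600 equiv | 3.7 mol% |  | 20 h |

- alpha (time / h: G / %, Z / %): 1.50: 88.7, 9.7; 4.00: 78.4, 14.8; 8.00: 68.1, 15.7; 20.0: 52.9, 11.8
- delta (time / h: G / %, Z / %): 2.50: 80.0, 15.3; 8.00: 65.9, 16.5; 12.0: 59.9, 13.7; 20.0: 51.0, 12.3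
- zeta (time / h: G / %, Z / %): 5.00: 65.8, 17.6; 10.0: 53.3, 15.1; 15.0: 46.2, 12.0; 20.0: 41.4, 10.8

(readings scatter by 0.5 percentage points)

- in percentages every species weighs as the G in it: one X counts as two
- the analysis behind the earlier runs scatters by 0.5 percentage points, standard deviation
- candidate steps: Q + L <-> E; G + Z -> X; J <-> L + Z; G + E <-> J
- the reaction counts as stopped when no species that holds the G changes by six tenths of a point or more over the second half of the time

- at 20 h, what has stopped the reaction, if anything has (forward and back rates have come level / Q has run out first / all of G has reacted / it is still moving / no working catalyst is left)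
- part of the G gone at 20 h
- the Z standing at 20 h, as a percentage of the G charged
- the X standing at 20 h, as a percentage of the G charged
- amount of Z if the flask were left three thousand times as long, in percent of the G charged

Both read X as the remainder of G and Z: 35.3% in alpha and 36.7% in delta at 20.0 h. The gap of 1.4 percentage points is near the scatter of a difference of two remainders, four readings in all, 1 point. The scale between the views has its zero where two runs differing in L end level. From alpha to delta it reads 0.0878: that is n, the loading exponent, the logarithm of the ratio of X in two runs over the logarithm of the ratio of their L, at equal cG and time. It is an apparent order in L, and proportion means an exponent of 1.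

The first chemist, holding to proportion, scales alpha down to the flask's loading and gets X of 25.1%. The second answers with zeta: at the flask's loading but with cG of 0.30 M, its X is 47.8%, more than alpha's. My own reckoning carries the measured n from alpha and gives X of 34.3%.

The forecast takes the second side, holding that “Z sits near a catalysed equilibrium”: it is still moving, conversion 43%, Z 11.5%, X 31.5%, and Z on the long wait asked about 0.01%. Its X lies below mine.

The flask gives: it is still moving, with 16 points of movement over the second half; conversion 45.6%, Z 11.6%, X 33.9%, and Z on the long wait 0.00887%. The forecast stands, and X is well above the proportional figure.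

    Q + L ⇌ E (K = 4.20 M⁻¹, k = 1900 M⁻¹ h⁻¹)
    G + Z → X (k = 0.500 M⁻¹ h⁻¹)
    J ⇌ L + Z (K = 0.900 M, k = 28.0 h⁻¹)
    G + E ⇌ J (K = 1.10 M⁻¹, k = 180 M⁻¹ h⁻¹)

The first chemist keeps the early hours: G lost per hour in the flask up to 2.00 h is 0.699 of that read in alpha up to 1.50 h, a shorter window, close to the loading ratio of 0.712. For a neighbour of the flask with 2.2 mol% of L, n carried from the flask gives X of 32.4%; the neighbour gives 30.1%, less. Between these two loadings the exponent reads 0.227, larger than n. Z in the neighbour stands at 11.1%, against 11.6% in the flask.

The earlier runs and the new flask were generated by integration with made-up constants, noise included.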